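**Plan**

- Retrosynthesis: the sulfate S–O bond is cut last. The hydroxyethyl oxygen (arm on C1 of ring A) is then reconnected to the diarylmethane carbon (on C2), giving a 1-aryl-isochroman. Ring A of that isochroman is cut at C1–C2, C3–C4 and C5–C6 into a tethered 1,7-diyne ether and a two-carbon 1,2-diborylalkyne.
- Enabling feature: ring A carries the CH2CH2O arm on C1 and the CH2Ar carbon on the neighbouring C2, with Br on C3, OH on C4 and C5, and H on C6. An oxygen tether between the two arms therefore makes ring A the benzo ring of an isochroman. Its carbons map onto a bromoalkyne (C2, C3), the diborylalkyne (C4, C5, latent hydroxyls) and a terminal alkyne (C6, C1).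
- Forward: ring B is prepared first from vanillin as a benzyl-protected 2,3-dibromo-4,5-dihydroxybenzaldehyde. Ethyne is added, the alkyne terminus is brominated and the but-3-ynyl ether is installed.
- One cyclotrimerisation then closes the dihydropyran and ring A together. C–B oxidation, reductive opening of the benzhydrylic C–O bond, debenzylation and O-sulfation complete the chain.
- Stereochemistry: the target is achiral. The single benzylic stereocentre created in step 4 is carried as the racemate and erased in step 9.

Key step: step 7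

Assumption: the target is taken as the free alkyl hydrogen sulfate as drawn; it is released from its ammonium salt by cold acidic ion exchange and kept cold in solution or freeze-dried.

**Route**

Step 1
Reactants: 1 vanillin
Product: 2 2,3-dibromo-4-hydroxy-5-methoxybenzaldehyde
Conditions: Br2 (2.3 equiv), Fe powder (cat.), AcOH, rt
Reagents that add atoms: bromine, BrBr
Why: Electrophilic aromatic bromination in which the free phenol directs the first bromine ortho to itself and the methoxy group directs the second para to itself, the established dibromination pattern of vanillin.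

Step 2
Reactants: 2 2,3-dibromo-4-hydroxy-5-methoxybenzaldehyde
Product: 3 2,3-dibromo-4,5-dihydroxybenzaldehyde
Conditions: AlCl3 (1.2 equiv), pyridine (4.5 equiv), CH2Cl2, reflux; then 2 M HCl
Reagents that add atoms: none
Why: Lewis acid-assisted O-demethylation of a guaiacol, in which aluminium chelated between the phenoxide and the neighbouring methoxy oxygen activates the methyl group for SN2 removal by pyridine, the standard conversion of vanillin-type aldehydes into protocatechualdehydes.

Step 3
Reactants: 3 2,3-dibromo-4,5-dihydroxybenzaldehyde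
Product: 4 4,5-bis(benzyloxy)-2,3-dibromobenzaldehyde
Conditions: BnBr (2.3 equiv), K2CO3 (3 equiv), DMF, 50 °C
Reagents that add atoms: benzyl bromide, BrCc1ccccc1
Why: Williamson ether synthesis on both phenoxides, chosen because aryl benzyl ethers are good cation-stabilising donors for steps 6 and 9 and can later be removed at low temperature without harming the aryl bromides or the primary alcohol.

Step 4
Reactants: 4 4,5-bis(benzyloxy)-2,3-dibromobenzaldehyde; 5 ethynylmagnesium bromide
Product: 6 rac-1-[4,5-bis(benzyloxy)-2,3-dibromophenyl]prop-2-yn-1-ol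
Conditions: 5 (0.5 M in THF, 1.3 equiv), THF, −20 → 0 °C; then H2O
Reagents that add atoms: none
Why: Grignard 1,2-addition of an alkynyl nucleophile to an aryl aldehyde, which does not exchange with the aryl bromides and sets the carbinol centre without control, as intended, since this centre is erased in step 9.

Step 5
Reactants: 6 rac-1-[4,5-bis(benzyloxy)-2,3-dibromophenyl]prop-2-yn-1-ol
Product: 7 rac-1-[4,5-bis(benzyloxy)-2,3-dibromophenyl]-3-bromoprop-2-yn-1-ol
Conditions: NBS (1.1 equiv), AgNO3 (10 mol%), acetone, rt, dark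
Reagents that add atoms: N-bromosuccinimide, O=C1CCC(=O)N1Br
Why: Silver-catalysed electrophilic bromination of a terminal alkyne through the silver acetylide, which is fast enough to leave the free carbinol and the doubly brominated, deactivated arene untouched and is carried out before the second terminal alkyne is introduced.

Step 6
Reactants: 7 rac-1-[4,5-bis(benzyloxy)-2,3-dibromophenyl]-3-bromoprop-2-yn-1-ol; 8 3-butyn-1-ol
Product: 9 rac-1,2-bis(benzyloxy)-3,4-dibromo-5-[3-bromo-1-(but-3-yn-1-yloxy)prop-2-yn-1-yl]benzene
Conditions: 8 (5 equiv), FeCl3 (10 mol%), MeCN, rt → 40 °C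
Reagents that add atoms: none
Why: Lewis acid-catalysed direct propargylic substitution of the SN1 type, in which the secondary carbinol ionises to a cation stabilised by the para-benzyloxy aryl ring and the alkynyl group and is captured at the propargylic carbon by the excess primary alcohol, which suppresses self-etherification.

Step 7
Reactants: 9 rac-1,2-bis(benzyloxy)-3,4-dibromo-5-[3-bromo-1-(but-3-yn-1-yloxy)prop-2-yn-1-yl]benzene; 10 bis(pinacolboryl)acetylene
Product: 11 rac-1-[4,5-bis(benzyloxy)-2,3-dibromophenyl]-8-bromo-6,7-bis(4,4,5,5-tetramethyl-1,3,2-dioxaborolan-2-yl)isochromane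
Conditions: Cp*RuCl(cod) (10 mol%), 10 (3 equiv), 1,2-dichloroethane, rt → 60 °C, slow addition of 9 by syringe pump, Ar
Reagents that add atoms: none
Why: Proposed new method: the Cp*RuCl fragment should couple the two tethered alkynes of 9 oxidatively to a ruthenacyclopentadiene, joining the two internal alkyne carbons (the future C1–C2 bond of ring A) and so closing the six-membered dihydropyran by an intramolecular metal-templated C–C coupling; insertion of the diborylalkyne 10 and reductive elimination then form C3–C4 and C5–C6 and close ring A as a benzene in a formal [2+2+2] cycloaddition. The closest known reaction type is the ruthenium- or cobalt-catalysed cyclotrimerisation of 1,6- and 1,7-diynes, including diynes with 1-haloalkyne termini, with alkynylboronates; a bromoalkyne terminus and a 1,2-diborylalkyne partner have not been combined on a 1,7-diyne ether. No stereocentre is created, and the existing benzylic centre is untouched and stays racemic. Regiochemistry is not in question, because the ether tether fixes the orientation of the diyne and the monoalkyne is symmetric, so that Br must end on C3, H on C6 and the two boryl groups on C4 and C5. The step needs chemoselectivity for cross- over self-cyclotrimerisation and survival of the alkynyl C–Br bond; slow addition of 9 to an excess of the hindered alkyne 10, which does not trimerise with itself, and the known tolerance of this ruthenium fragment for 1-haloalkynes should secure both.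

Step 8
Reactants: 11 rac-1-[4,5-bis(benzyloxy)-2,3-dibromophenyl]-8-bromo-6,7-bis(4,4,5,5-tetramethyl-1,3,2-dioxaborolan-2-yl)isochromane
Product: 12 rac-1-[4,5-bis(benzyloxy)-2,3-dibromophenyl]-8-bromoisochromane-6,7-diol
Conditions: NaBO3·4H2O (6 equiv), THF/H2O (1:1), rt, Ar; then aq. NH4Cl
Reagents that add atoms: sodium perborate tetrahydrate, [Na+].[Na+].O[B-]1(O)OO[B-](O)(O)OO1
Why: Oxidation of aryl boronates by 1,2-migration of the aryl group from boron to peroxide oxygen, run with the mild perborate under argon so that the emerging bromocatechol is not over-oxidised and the benzyl ethers, aryl bromides and cyclic ether are unaffected.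

Step 9
Reactants: 12 rac-1-[4,5-bis(benzyloxy)-2,3-dibromophenyl]-8-bromoisochromane-6,7-diol
Product: 13 4-{[4,5-bis(benzyloxy)-2,3-dibromophenyl]methyl}-3-bromo-5-(2-hydroxyethyl)benzene-1,2-diol
Conditions: Et3SiH (4 equiv), TFA/CH2Cl2 (1:4), 0 °C → rt, short reaction time; then MeOH, aq. NaHCO3
Reagents that add atoms: none
Why: Ionic hydrogenation of a diarylmethyl ether, in which protonation opens the C1–O bond to a benzhydryl cation stabilised by the para-hydroxyl of ring A and the para-benzyloxy group of ring B and the silane delivers hydride irreversibly, while brief exposure to dilute acid leaves the aryl benzyl ethers in place and the bicarbonate work-up frees any acylated primary hydroxyl.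

Step 10
Reactants: 13 4-{[4,5-bis(benzyloxy)-2,3-dibromophenyl]methyl}-3-bromo-5-(2-hydroxyethyl)benzene-1,2-diol
Product: 14 3-bromo-4-[(2,3-dibromo-4,5-dihydroxyphenyl)methyl]-5-(2-hydroxyethyl)benzene-1,2-diol
Conditions: BCl3 (1 M in CH2Cl2, 8 equiv), pentamethylbenzene (6 equiv), CH2Cl2, −78 → −40 °C; then MeOH, H2O
Reagents that add atoms: none
Why: Lewis acid-mediated debenzylation of aryl benzyl ethers with a non-basic cation scavenger, which works at low temperature where the borate of the primary alcohol is not converted into a chloride and the aryl bromides and the diarylmethane are inert.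

Step 11
Reactants: 14 3-bromo-4-[(2,3-dibromo-4,5-dihydroxyphenyl)methyl]-5-(2-hydroxyethyl)benzene-1,2-diol
Product: 16 2-{3-bromo-2-[(2,3-dibromo-4,5-dihydroxyphenyl)methyl]-4,5-dihydroxyphenyl}ethyl hydrogen sulfate, via triethylammonium alkyl sulfate 15 (not isolated)
Conditions: SO3·NEt3 (1.3 equiv), pyridine, 0 °C → rt, Ar; then Dowex 50W-X8 (H+ form), MeOH/H2O, 0 °C
Reagents that add atoms: sulfur trioxide–triethylamine complex, CC[N+](CC)(CC)S(=O)(=O)[O-]
Why: O-Sulfation with a sulfur trioxide–amine complex, in which the primary aliphatic hydroxyl is far more nucleophilic than the four un-ionised, hydrogen-bonded and bromine-flanked phenols, so that a slight excess of the mild reagent should give the monoalkyl sulfate, which cation exchange converts into the free acid.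

**Compound list**

1 | vanillin | COc1cc(C=O)ccc1O | starting material
2 | 2,3-dibromo-4-hydroxy-5-methoxybenzaldehyde | COc1cc(C=O)c(Br)c(Br)c1O | intermediate
3 | 2,3-dibromo-4,5-dihydroxybenzaldehyde | O=Cc1cc(O)c(O)c(Br)c1Br | intermediate
4 | 4,5-bis(benzyloxy)-2,3-dibromobenzaldehyde | O=Cc1cc(OCc2ccccc2)c(OCc2ccccc2)c(Br)c1Br | intermediate
5 | ethynylmagnesium bromide | C#C[Mg]Br | starting material
6 | rac-1-[4,5-bis(benzyloxy)-2,3-dibromophenyl]prop-2-yn-1-ol | C#CC(O)c1cc(OCc2ccccc2)c(OCc2ccccc2)c(Br)c1Br | intermediate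
7 | rac-1-[4,5-bis(benzyloxy)-2,3-dibromophenyl]-3-bromoprop-2-yn-1-ol | BrC#CC(O)c1cc(OCc2ccccc2)c(OCc2ccccc2)c(Br)c1Br | intermediate
8 | 3-butyn-1-ol | C#CCCO | starting material
9 | rac-1,2-bis(benzyloxy)-3,4-dibromo-5-[3-bromo-1-(but-3-yn-1-yloxy)prop-2-yn-1-yl]benzene | C#CCCOC(C#CBr)c1cc(OCc2ccccc2)c(OCc2ccccc2)c(Br)c1Br | intermediate
10 | bis(pinacolboryl)acetylene [1,2-bis(4,4,5,5-tetramethyl-1,3,2-dioxaborolan-2-yl)ethyne] | CC1(C)OB(C#CB2OC(C)(C)C(C)(C)O2)OC1(C)C | starting material
11 | rac-1-[4,5-bis(benzyloxy)-2,3-dibromophenyl]-8-bromo-6,7-bis(4,4,5,5-tetramethyl-1,3,2-dioxaborolan-2-yl)isochromane | CC1(C)OB(OC1(C)C)c1cc2CCOC(c3cc(OCc4ccccc4)c(OCc4ccccc4)c(Br)c3Br)c2c(Br)c1B1OC(C)(C)C(C)(C)O1 | intermediate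
12 | rac-1-[4,5-bis(benzyloxy)-2,3-dibromophenyl]-8-bromoisochromane-6,7-diol | Oc1cc2CCOC(c3cc(OCc4ccccc4)c(OCc4ccccc4)c(Br)c3Br)c2c(Br)c1O | intermediate
13 | 4-{[4,5-bis(benzyloxy)-2,3-dibromophenyl]methyl}-3-bromo-5-(2-hydroxyethyl)benzene-1,2-diol | OCCc1cc(O)c(O)c(Br)c1Cc1cc(OCc2ccccc2)c(OCc2ccccc2)c(Br)c1Br | intermediate
14 | 3-bromo-4-[(2,3-dibromo-4,5-dihydroxyphenyl)methyl]-5-(2-hydroxyethyl)benzene-1,2-diol | OCCc1cc(O)c(O)c(Br)c1Cc1cc(O)c(O)c(Br)c1Br | intermediate
15 | triethylammonium 2-{3-bromo-2-[(2,3-dibromo-4,5-dihydroxyphenyl)methyl]-4,5-dihydroxyphenyl}ethyl sulfate | CC[NH+](CC)CC.[O-]S(=O)(=O)OCCc1cc(O)c(O)c(Br)c1Cc1cc(O)c(O)c(Br)c1Br | intermediate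
16 | 2-{3-bromo-2-[(2,3-dibromo-4,5-dihydroxyphenyl)methyl]-4,5-dihydroxyphenyl}ethyl hydrogen sulfate | O=S(=O)(O)OCCc1cc(O)c(O)c(Br)c1Cc1cc(O)c(O)c(Br)c1Br | target

**Step count and risks**

Total step count: 11. Longest linear sequence: 11 steps (from vanillin; 3-butyn-1-ol, ethynylmagnesium bromide and the diborylalkyne are commercial).

Steps most likely to fail:

1. Step 7 (cyclotrimerisation). The hindered diborylalkyne may fail to insert into the ruthenacycle, so that self-oligomerisation of the diyne or oxidative addition of the alkynyl C–Br bond to the catalyst takes over. The fallback builds ring A from a preformed arene by known chemistry and sets out from aldehyde 4.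
   - Aldehyde 4 and commercial homovanillyl alcohol [2-(4-hydroxy-3-methoxyphenyl)ethanol] would undergo an acid-promoted oxa-Pictet–Spengler cyclisation (TMSOTf, CH2Cl2, 0 °C). Closure para to the methoxy group should give rac-1-[4,5-bis(benzyloxy)-2,3-dibromophenyl]-6-methoxyisochroman-7-ol F1.
   - Bromination with NBS at the only free position ortho to the phenol should then give rac-1-[4,5-bis(benzyloxy)-2,3-dibromophenyl]-8-bromo-6-methoxyisochroman-7-ol F2.
   - Oxidative O-demethylation of the guaiacol unit with 2-iodoxybenzoic acid in DMF should lead to rac-1-[4,5-bis(benzyloxy)-2,3-dibromophenyl]-8-bromoisochromane-6,7-dione F3. Reduction with Na2S2O4 converts this into 12, where the route resumes at step 9.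

2. Step 6 (propargylic etherification). Ionisation of the carbinol may be slow because the two bromines and the ortho substituent weaken aryl donation, which would let Meyer–Schuster rearrangement or self-etherification compete. The fallback replaces dehydrative substitution by a preformed leaving group and sets out from 7.
   - Cl3CCN with catalytic DBU in CH2Cl2 at 0 °C should give rac-1-[4,5-bis(benzyloxy)-2,3-dibromophenyl]-3-bromoprop-2-yn-1-yl 2,2,2-trichloroacetimidate F4.
   - Catalytic TMSOTf at −40 °C in the presence of 3-butyn-1-ol 8 should then deliver 9, where the route resumes at step 7.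

3. Step 11 (selective sulfation). Transfer of sulfur trioxide to the acidic bromocatechol hydroxyls may compete with the primary alcohol and give mixed or multiple sulfates. The fallback masks the phenols and sets out from 14.
   - Exhaustive silylation (TBSCl, imidazole, DMF) should give 2-{3-bromo-2-[(2,3-dibromo-4,5-bis(tert-butyldimethylsilyloxy)phenyl)methyl]-4,5-bis(tert-butyldimethylsilyloxy)phenyl}ethyl tert-butyldimethylsilyl ether F5.
   - Mild acid methanolysis (pyridinium p-toluenesulfonate, MeOH, rt) cleaves only the alkyl silyl ether and should give 2-{3-bromo-2-[(2,3-dibromo-4,5-bis(tert-butyldimethylsilyloxy)phenyl)methyl]-4,5-bis(tert-butyldimethylsilyloxy)phenyl}ethanol F6.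
   - Sulfation with SO3·pyridine in DMF should give 2-{3-bromo-2-[(2,3-dibromo-4,5-bis(tert-butyldimethylsilyloxy)phenyl)methyl]-4,5-bis(tert-butyldimethylsilyloxy)phenyl}ethyl hydrogen sulfate F7.
   - Fluoride desilylation (KF, MeOH) followed by the same acidic ion exchange returns to the route at 16.

**Further compounds**

F1 | step 7 | rac-1-[4,5-bis(benzyloxy)-2,3-dibromophenyl]-6-methoxyisochroman-7-ol | COc1cc2CCOC(c3cc(OCc4ccccc4)c(OCc4ccccc4)c(Br)c3Br)c2cc1O
F2 | step 7 | rac-1-[4,5-bis(benzyloxy)-2,3-dibromophenyl]-8-bromo-6-methoxyisochroman-7-ol | COc1cc2CCOC(c3cc(OCc4ccccc4)c(OCc4ccccc4)c(Br)c3Br)c2c(Br)c1O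
F3 | step 7 | rac-1-[4,5-bis(benzyloxy)-2,3-dibromophenyl]-8-bromoisochromane-6,7-dione | O=C1C=C2CCOC(c3cc(OCc4ccccc4)c(OCc4ccccc4)c(Br)c3Br)C2=C(Br)C1=O
F4 | step 6 | rac-1-[4,5-bis(benzyloxy)-2,3-dibromophenyl]-3-bromoprop-2-yn-1-yl 2,2,2-trichloroacetimidate | BrC#CC(OC(=N)C(Cl)(Cl)Cl)c1cc(OCc2ccccc2)c(OCc2ccccc2)c(Br)c1Br
F5 | step 11 | 2-{3-bromo-2-[(2,3-dibromo-4,5-bis(tert-butyldimethylsilyloxy)phenyl)methyl]-4,5-bis(tert-butyldimethylsilyloxy)phenyl}ethyl tert-butyldimethylsilyl ether | CC(C)(C)[Si](C)(C)OCCc1cc(O[Si](C)(C)C(C)(C)C)c(O[Si](C)(C)C(C)(C)C)c(Br)c1Cc1cc(O[Si](C)(C)C(C)(C)C)c(O[Si](C)(C)C(C)(C)C)c(Br)c1Br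
F6 | step 11 | 2-{3-bromo-2-[(2,3-dibromo-4,5-bis(tert-butyldimethylsilyloxy)phenyl)methyl]-4,5-bis(tert-butyldimethylsilyloxy)phenyl}ethanol | OCCc1cc(O[Si](C)(C)C(C)(C)C)c(O[Si](C)(C)C(C)(C)C)c(Br)c1Cc1cc(O[Si](C)(C)C(C)(C)C)c(O[Si](C)(C)C(C)(C)C)c(Br)c1Br
F7 | step 11 | 2-{3-bromo-2-[(2,3-dibromo-4,5-bis(tert-butyldimethylsilyloxy)phenyl)methyl]-4,5-bis(tert-butyldimethylsilyloxy)phenyl}ethyl hydrogen sulfate | OS(=O)(=O)OCCc1cc(O[Si](C)(C)C(C)(C)C)c(O[Si](C)(C)C(C)(C)C)c(Br)c1Cc1cc(O[Si](C)(C)C(C)(C)C)c(O[Si](C)(C)C(C)(C)C)c(Br)c1Br
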